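**Retrosynthetic overview**

1. Target 19 ⇒ macrocyclic α-bromobutenolide 18 by a last-step Stille hydroxymethylation (C11–C13).
2. 18 ⇒ open-chain enal 14: the ten-membered carbocycle is closed last, by an intramolecular vinylogous aldol condensation (C5=C6) onto the existing butenolide.
3. 14 ⇒ aldehyde 10 + 3,4-dibromofuran-2(5H)-one 11: the key C7–C8 bond comes from a Ni/Cr coupling in which C4 of the bromobutenolide, normally an acceptor carbon, acts as a β-acylvinyl anion (homoenolate-type d3 donor) toward the C8 aldehyde; the chiral ligand sets C8.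
4. 10 ⇒ dihydropyranone 4 ⇒ prenal 1 + Danishefsky's diene 2: a catalytic asymmetric hetero-Diels–Alder reaction sets C2, and axial MeLi addition on the temporary pyran ring relays C2 to C10 before the ring is opened.
5. Ring order: pyran template (made first, then opened) → butenolide (bought as 11) → ten-membered ring (last).

Assumption: positions are cited in germacrane numbering (C8 = methacrylate carbinol, C10 = tertiary carbinol, C2 = acetate carbinol, C6/C7/C11/C12 = lactone carbons, C13 = CH2OH); the ligand enantiomers named in steps 1 and 7 are taken to induce the sense shown, and the antipodes are equally available if the sense is opposite.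

**Route**

Step 1
Reactants: 1 3-methylbut-2-enal; 2 Danishefsky's diene
Product: 4 (2S)-2-(2-methylprop-1-en-1-yl)-2,3-dihydro-4H-pyran-4-one, via aldol silyl ether 3 (not isolated)
Conditions: (S)-BINOL (20 mol %), Ti(OiPr)4 (10 mol %), 4 Å MS, Et2O, −20 °C; then CF3CO2H, CH2Cl2, 0 °C
Reagents that add atoms: none
Why: Keck-type catalytic asymmetric Mukaiyama aldol/hetero-Diels–Alder reaction, in which the titanium BINOLate shields one aldehyde face to set C2 (S) and CF3CO2H closes the aldol to the dihydropyranone with loss of methanol and the silyl group.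

Step 2
Reactants: 4 (2S)-2-(2-methylprop-1-en-1-yl)-2,3-dihydro-4H-pyran-4-one
Product: 5 (2S,4S)-4-methyl-2-(2-methylprop-1-en-1-yl)-3,4-dihydro-2H-pyran-4-ol
Conditions: MeLi, Et2O, −78 °C; pH 7 buffer quench
Reagents that add atoms: methyllithium, [Li]C
Why: 1,2-addition of an organolithium to the vinylogous ester carbonyl, with axial attack on the half-chair (as for 5-substituted cyclohexenones) placing the new OH cis to the pseudo-equatorial isobutenyl group, which sets C10 (S) anti to the C2 oxygen in the open chain.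

Step 3
Reactants: 5 (2S,4S)-4-methyl-2-(2-methylprop-1-en-1-yl)-3,4-dihydro-2H-pyran-4-ol
Product: 7 (4S,6S)-4-methyl-6-(2-methylprop-1-en-1-yl)oxane-2,4-diol, via organomercurial 6 (not isolated)
Conditions: Hg(OAc)2 (1.05 equiv), THF/H2O, 0 °C; then NaBH4, aq NaOH, 0 °C
Reagents that add atoms: water, O
Why: Oxymercuration–demercuration (the glycal to 2-deoxy-lactol hydration) adds water to the enol ether, which reacts far faster than the trisubstituted alkene, and avoids the acid that would ionise the tertiary allylic alcohol; the anomeric centre is formed as a mixture and is lost later.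

Step 4
Reactants: 7 (4S,6S)-4-methyl-6-(2-methylprop-1-en-1-yl)oxane-2,4-diol
Product: 8 (1E,3R,5S)-1-(2,2-dimethylhydrazinylidene)-3,7-dimethyloct-6-ene-3,5-diol
Conditions: Me2NNH2, AcOH (cat.), EtOH, 40 °C
Reagents that add atoms: N,N-dimethylhydrazine, CN(C)N
Why: Hydrazone condensation on the open-chain aldehyde tautomer of the lactol gives the acyclic hydrazone and frees the C2 hydroxyl.

Step 5
Reactants: 8 (1E,3R,5S)-1-(2,2-dimethylhydrazinylidene)-3,7-dimethyloct-6-ene-3,5-diol
Product: 9 (4S,6R,8E)-8-(2,2-dimethylhydrazinylidene)-6-hydroxy-2,6-dimethyloct-2-en-4-yl acetate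
Conditions: Ac2O, pyridine, DMAP (cat.), CH2Cl2, 0 °C
Reagents that add atoms: acetic anhydride, CC(=O)OC(C)=O
Why: DMAP-catalysed acetylation takes the secondary allylic C2 alcohol and leaves the tertiary C10 alcohol and the hydrazone untouched.

Step 6
Reactants: 9 (4S,6R,8E)-8-(2,2-dimethylhydrazinylidene)-6-hydroxy-2,6-dimethyloct-2-en-4-yl acetate
Product: 10 (4S,6S)-6-hydroxy-2,6-dimethyl-8-oxooct-2-en-4-yl acetate
Conditions: CuCl2, THF/pH 7 phosphate buffer, 0 °C → rt
Reagents that add atoms: water, O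
Why: Copper-promoted hydrolysis of the dimethylhydrazone at neutral pH releases the β-hydroxy aldehyde without dehydration, retro-aldol cleavage or loss of the allylic acetate.

Step 7
Reactants: 10 (4S,6S)-6-hydroxy-2,6-dimethyl-8-oxooct-2-en-4-yl acetate; 11 3,4-dibromofuran-2(5H)-one
Product: 12 (4S,6R,8R)-8-(4-bromo-5-oxo-2,5-dihydrofuran-3-yl)-6,8-dihydroxy-2,6-dimethyloct-2-en-4-yl acetate
Conditions: CrCl2 (4 equiv), (S)-N-[2-(4-isopropyl-4,5-dihydrooxazol-2-yl)-6-methylphenyl]methanesulfonamide (4 equiv), Et3N (4 equiv), NiCl2 (3 mol %), THF, rt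
Reagents that add atoms: none
Why: Proposed new method: zerovalent nickel inserts into the more electron-poor C4–Br bond (β to the lactone carbonyl, the site that also reacts first in palladium couplings of 11), transmetalation to trivalent chromium gives a β-acylvinyl chromium (a d3, homoenolate-type donor at a normally electrophilic carbon) that adds to the C8 aldehyde inside the chiral sulfonamide–chromium complex, which selects the aldehyde face and sets 8R; closest known reaction type: Kishi's ligand-controlled Nozaki–Hiyama–Kishi coupling of β-iodoacrylates and β-halo enones with aldehydes.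

Step 8
Reactants: 12 (4S,6R,8R)-8-(4-bromo-5-oxo-2,5-dihydrofuran-3-yl)-6,8-dihydroxy-2,6-dimethyloct-2-en-4-yl acetate
Product: 13 (1R,3S,5S)-5-acetoxy-1-(4-bromo-5-oxo-2,5-dihydrofuran-3-yl)-3-hydroxy-3,7-dimethyloct-6-en-1-yl 2-methylprop-2-enoate
Conditions: methacrylic anhydride, Et3N, DMAP (cat.), CH2Cl2, 0 °C → rt
Reagents that add atoms: methacrylic anhydride, C=C(C)C(=O)OC(=O)C(C)=C
Why: DMAP-catalysed esterification acylates the only secondary alcohol (C8) and leaves the tertiary C10 alcohol free.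

Step 9
Reactants: 13 (1R,3S,5S)-5-acetoxy-1-(4-bromo-5-oxo-2,5-dihydrofuran-3-yl)-3-hydroxy-3,7-dimethyloct-6-en-1-yl 2-methylprop-2-enoate
Product: 14 (1R,3S,5S,6E)-5-acetoxy-1-(4-bromo-5-oxo-2,5-dihydrofuran-3-yl)-3-hydroxy-3,7-dimethyl-8-oxooct-6-en-1-yl 2-methylprop-2-enoate
Conditions: SeO2, 1,4-dioxane, 80 °C
Reagents that add atoms: selenium dioxide, O=[Se]=O
Why: Riley allylic oxidation (ene reaction then 2,3-shift) attacks the (E)-methyl of the only electron-rich trisubstituted alkene and gives the (E)-enal, which fixes the C3=C4 geometry; the methacrylate and butenolide alkenes are electron-poor and do not react.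

Step 10
Reactants: 14 (1R,3S,5S,6E)-5-acetoxy-1-(4-bromo-5-oxo-2,5-dihydrofuran-3-yl)-3-hydroxy-3,7-dimethyl-8-oxooct-6-en-1-yl 2-methylprop-2-enoate
Product: 18 (4R,6S,8S,9E,11E)-8-acetoxy-3-bromo-6-hydroxy-6,10-dimethyl-2-oxo-2,4,5,6,7,8-hexahydrocyclodeca[b]furan-4-yl 2-methylprop-2-enoate, via bis-silylated siloxyfuran 15 (not isolated), via macrocyclic aldol silyl ether 16 (not isolated), via C10-silylated ylidene lactone 17 (not isolated)
Conditions: TMSOTf (2.5 equiv), Et3N (4 equiv), CH2Cl2 (1 mM), −78 → 0 °C; then DBU, 0 °C → rt; then citric acid, MeOH/H2O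
Reagents that add atoms: none
Why: Proposed new method: soft enolisation gives the aromatic 2-siloxyfuran, whose C6 adds to the TMSOTf-activated enal (intramolecular vinylogous Mukaiyama aldol), and DBU then expels silanolate from C5 (E1cB) to give the C5=C6 ylidene, the ten-membered ring allowing only the geometry with C4 cis to C7 (5E), while the acidic work-up removes the C10 silyl ether; closest known reaction type: the one-pot silyl triflate/amine then DBU vinylogous aldol condensation of 3-bromo-4-substituted furan-2(5H)-ones with aldehydes used for rubrolides, here run intramolecularly at high dilution.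

Step 11
Reactants: 18 (4R,6S,8S,9E,11E)-8-acetoxy-3-bromo-6-hydroxy-6,10-dimethyl-2-oxo-2,4,5,6,7,8-hexahydrocyclodeca[b]furan-4-yl 2-methylprop-2-enoate
Product: 19 (4R,6S,8S,9E,11E)-8-acetoxy-6-hydroxy-3-(hydroxymethyl)-6,10-dimethyl-2-oxo-2,4,5,6,7,8-hexahydrocyclodeca[b]furan-4-yl 2-methylprop-2-enoate
Conditions: Bu3SnCH2OH, Pd2(dba)3 (5 mol %), AsPh3 (20 mol %), CuI (10 mol %), NMP, 40 °C
Reagents that add atoms: (tributylstannyl)methanol, CCCC[Sn](CCCC)(CCCC)CO
Why: Stille cross-coupling (hydroxymethylation) at the activated α-bromo enoate; oxidative addition there is fast at low temperature, the conditions are neutral so the methacrylate cannot migrate to the new primary alcohol, and no protecting group is needed.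

**Compound list**

1 | 3-methylbut-2-enal (prenal) | CC(C)=CC=O | starting material
2 | (E)-1-methoxy-3-(trimethylsilyloxy)buta-1,3-diene (Danishefsky's diene) | CO/C=C/C(=C)O[Si](C)(C)C | starting material
3 | (1E,5S)-1-methoxy-7-methyl-5-(trimethylsilyloxy)octa-1,6-dien-3-one | CO/C=C/C(=O)C[C@H](O[Si](C)(C)C)C=C(C)C | intermediate
4 | (2S)-2-(2-methylprop-1-en-1-yl)-2,3-dihydro-4H-pyran-4-one | O=C1C=CO[C@H](C=C(C)C)C1 | intermediate
5 | (2S,4S)-4-methyl-2-(2-methylprop-1-en-1-yl)-3,4-dihydro-2H-pyran-4-ol (OH cis to the isobutenyl group) | C[C@@]1(O)C=CO[C@H](C=C(C)C)C1 | intermediate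
6 | [(4S,6S)-2,4-dihydroxy-4-methyl-6-(2-methylprop-1-en-1-yl)oxan-3-yl]mercury acetate (mixture at C2 and C3) | CC(=O)O[Hg]C1C(O)O[C@H](C=C(C)C)C[C@]1(C)O | intermediate
7 | (4S,6S)-4-methyl-6-(2-methylprop-1-en-1-yl)oxane-2,4-diol (anomer mixture) | OC1C[C@@](C)(O)C[C@@H](C=C(C)C)O1 | intermediate
8 | (1E,3R,5S)-1-(2,2-dimethylhydrazinylidene)-3,7-dimethyloct-6-ene-3,5-diol (same spatial arrangement as C10 and C2 of the target; the 3R label is a CIP priority effect) | CN(C)/N=C/C[C@@](C)(O)C[C@H](O)C=C(C)C | intermediate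
9 | (4S,6R,8E)-8-(2,2-dimethylhydrazinylidene)-6-hydroxy-2,6-dimethyloct-2-en-4-yl acetate | CN(C)/N=C/C[C@@](C)(O)C[C@H](OC(C)=O)C=C(C)C | intermediate
10 | (4S,6S)-6-hydroxy-2,6-dimethyl-8-oxooct-2-en-4-yl acetate | O=CC[C@@](C)(O)C[C@H](OC(C)=O)C=C(C)C | intermediate
11 | 3,4-dibromofuran-2(5H)-one | O=C1OCC(Br)=C1Br | starting material
12 | (4S,6R,8R)-8-(4-bromo-5-oxo-2,5-dihydrofuran-3-yl)-6,8-dihydroxy-2,6-dimethyloct-2-en-4-yl acetate | O[C@@H](C1=C(Br)C(=O)OC1)C[C@@](C)(O)C[C@H](OC(C)=O)C=C(C)C | intermediate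
13 | (1R,3S,5S)-5-acetoxy-1-(4-bromo-5-oxo-2,5-dihydrofuran-3-yl)-3-hydroxy-3,7-dimethyloct-6-en-1-yl 2-methylprop-2-enoate | C=C(C)C(=O)O[C@@H](C1=C(Br)C(=O)OC1)C[C@@](C)(O)C[C@H](OC(C)=O)C=C(C)C | intermediate
14 | (1R,3S,5S,6E)-5-acetoxy-1-(4-bromo-5-oxo-2,5-dihydrofuran-3-yl)-3-hydroxy-3,7-dimethyl-8-oxooct-6-en-1-yl 2-methylprop-2-enoate | C=C(C)C(=O)O[C@@H](C1=C(Br)C(=O)OC1)C[C@@](C)(O)C[C@H](OC(C)=O)/C=C(C)/C=O | intermediate
15 | 14 as its 2-(trimethylsilyloxy)furan with the C10 hydroxyl also silylated | C=C(C)C(=O)O[C@@H](c1coc(O[Si](C)(C)C)c1Br)C[C@@](C)(O[Si](C)(C)C)C[C@H](OC(C)=O)/C=C(C)/C=O | intermediate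
16 | ten-membered aldol adduct: C5 trimethylsilyl ether, C6–H, C10 trimethylsilyl ether (mixture at C5 and C6) | C=C(C)C(=O)O[C@@H]1C[C@@](C)(O[Si](C)(C)C)C[C@H](OC(C)=O)/C=C(C)/C(O[Si](C)(C)C)C2OC(=O)C(Br)=C21 | intermediate
17 | 18 as its C10 trimethylsilyl ether | C=C(C)C(=O)O[C@@H]1C[C@@](C)(O[Si](C)(C)C)C[C@H](OC(C)=O)/C=C(C)/C=C2/OC(=O)C(Br)=C21 | intermediate
18 | (4R,6S,8S,9E,11E)-8-acetoxy-3-bromo-6-hydroxy-6,10-dimethyl-2-oxo-2,4,5,6,7,8-hexahydrocyclodeca[b]furan-4-yl 2-methylprop-2-enoate | C=C(C)C(=O)O[C@@H]1C[C@@](C)(O)C[C@H](OC(C)=O)/C=C(C)/C=C2/OC(=O)C(Br)=C21 | intermediate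
19 | (4R,6S,8S,9E,11E)-8-acetoxy-6-hydroxy-3-(hydroxymethyl)-6,10-dimethyl-2-oxo-2,4,5,6,7,8-hexahydrocyclodeca[b]furan-4-yl 2-methylprop-2-enoate (CNP0246543.2; germacrane 2S,8R,10S,3E,5E) | C=C(C)C(=O)O[C@@H]1C[C@@](C)(O)C[C@H](OC(C)=O)/C=C(C)/C=C2/OC(=O)C(CO)=C21 | target

**Totals**

Total steps: 11. Longest linear sequence: 11 (1 → 19; 2 and 11 are bought).

**Three steps most likely to fail**

Step 10 (macrocyclisation). Risks are the entropic and transannular cost of closing a ten-membered ring, ionisation of the C8 ester next to the electron-rich siloxyfuran by the silyl triflate, and γ-enolisation of the acetoxy enal. The fallback closes the same bond by a Horner–Wadsworth–Emmons macrocyclisation and sets out from 10. Commercial mucobromic acid is condensed with dimethyl phosphite (addition to the aldehyde tautomer, then lactonisation) to give dimethyl (3,4-dibromo-5-oxo-2,5-dihydrofuran-2-yl)phosphonate F3. F3 replaces 11 in the Ni/Cr coupling of step 7 and gives the phosphonate alcohol F4. Methacryloylation as in step 8 gives the phosphonate methacrylate F5, and SeO2 oxidation as in step 9 gives the phosphonate enal F6. LiCl/DBU in MeCN at 1 mM (Masamune–Roush conditions) then forms C5=C6 directly, without silyl triflate, and the sequence comes back to the route at 18.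

Step 7 (key coupling). Risks are insertion at the wrong C–Br bond, reduction of the dibromide, and weak ligand control next to the free tertiary hydroxyl. The fallback separates bond formation from stereocontrol and sets out from 10 and 11. A ligand-free coupling (CrCl2, NiCl2 cat., DMF) gives 12 together with its 8-epimer, (4S,6R,8S)-8-(4-bromo-5-oxo-2,5-dihydrofuran-3-yl)-6,8-dihydroxy-2,6-dimethyloct-2-en-4-yl acetate F1. Dess–Martin oxidation of the mixture gives the single ketone, (4S,6S)-8-(4-bromo-5-oxo-2,5-dihydrofuran-3-yl)-6-hydroxy-2,6-dimethyl-8-oxooct-2-en-4-yl acetate F2. Reagent-controlled reduction with (S)-Me-CBS oxazaborolidine and BH3·SMe2 (butenolide carbon as the large group) then gives the 8R alcohol, and the sequence comes back to the route at 12.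

Step 11 (late hydroxymethylation). Risks are ionisation of the dienylic C2 acetate by zerovalent palladium and slow transmetalation at the hindered α-bromo lactone. The fallback reverses the roles at C13 and sets out from 18: CrCl2 with NiCl2 (cat.) in DMF turns the C11–Br bond into a vinylchromium nucleophile that adds to paraformaldehyde, with no palladium and no tin reagent. It gives 19 directly and makes no new compound.

**Further compounds**

F1 | step 7 | (4S,6R,8S)-8-(4-bromo-5-oxo-2,5-dihydrofuran-3-yl)-6,8-dihydroxy-2,6-dimethyloct-2-en-4-yl acetate | O[C@H](C1=C(Br)C(=O)OC1)C[C@@](C)(O)C[C@H](OC(C)=O)C=C(C)C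
F2 | step 7 | (4S,6S)-8-(4-bromo-5-oxo-2,5-dihydrofuran-3-yl)-6-hydroxy-2,6-dimethyl-8-oxooct-2-en-4-yl acetate | O=C(C1=C(Br)C(=O)OC1)C[C@@](C)(O)C[C@H](OC(C)=O)C=C(C)C
F3 | step 10 | dimethyl (3,4-dibromo-5-oxo-2,5-dihydrofuran-2-yl)phosphonate | COP(=O)(OC)C1OC(=O)C(Br)=C1Br
F4 | step 10 | (4S,6R,8R)-8-[4-bromo-2-(dimethoxyphosphoryl)-5-oxo-2,5-dihydrofuran-3-yl]-6,8-dihydroxy-2,6-dimethyloct-2-en-4-yl acetate (mixture at the phosphorus-bearing carbon) | O[C@@H](C1=C(Br)C(=O)OC1P(=O)(OC)OC)C[C@@](C)(O)C[C@H](OC(C)=O)C=C(C)C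
F5 | step 10 | (1R,3S,5S)-5-acetoxy-1-[4-bromo-2-(dimethoxyphosphoryl)-5-oxo-2,5-dihydrofuran-3-yl]-3-hydroxy-3,7-dimethyloct-6-en-1-yl 2-methylprop-2-enoate | C=C(C)C(=O)O[C@@H](C1=C(Br)C(=O)OC1P(=O)(OC)OC)C[C@@](C)(O)C[C@H](OC(C)=O)C=C(C)C
F6 | step 10 | (1R,3S,5S,6E)-5-acetoxy-1-[4-bromo-2-(dimethoxyphosphoryl)-5-oxo-2,5-dihydrofuran-3-yl]-3-hydroxy-3,7-dimethyl-8-oxooct-6-en-1-yl 2-methylprop-2-enoate | C=C(C)C(=O)O[C@@H](C1=C(Br)C(=O)OC1P(=O)(OC)OC)C[C@@](C)(O)C[C@H](OC(C)=O)/C=C(C)/C=O
F0 | step 11 | none | none
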